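# Synthesis design for the 2β,3β,13-trihydroxy C19 gibberellin (eighth member of the gibberellin A series) around a carbonate-to-carbon acyl transfer

Gibberellin numbering is used throughout: ring A = C1–C5, C10; ring B = C5, C6, C8, C9, C10; ring C = C8, C9, C11–C14; ring D = C8, C13–C16; C17 methylene, C18 methyl, C19 lactone carbonyl, C7 carboxyl. α is the face of ring A that carries the lactone bridge.

## The problem

The target 37, the 2β,3β,13-trihydroxy member of the C19 gibberellins, is a tetracycle in which ring A is trans-fused across C5–C10 to the cyclopentane ring B, ring B is cis-fused across C8–C9 to the bicyclo[3.2.1]octane of rings C and D, and a γ-lactone (C19) spans the α face of ring A from the quaternary C4 to the oxygen on C10. Nine stereocentres must be set (C2, C3, C4, C5, C6, C8, C9, C10 and C13), four of them fully substituted, together with the cis-2β,3β-diol, the bridgehead tertiary alcohol at C13 beside the C16 methylene and a hindered carboxyl on C6. C8 is the natural source of control: C13 is tied to it by the bridge, a ring B closure onto C9 is steered to the face away from the C15–C16 bridge, C6 and C5 can be placed on a ring B ketone by equilibration and vicinal control, C10 by addition to that ketone from its convex β face, C4 by delivery from the C10 oxygen, and C2 by attack on the face of ring A away from the lactone. The A/B junction is the trap, because closing ring B onto a trigonal C5 or C10 of a preformed ring A would favour the cis junction, so ring A is better closed onto a ring B that already carries trans substituents. Rough treatment is excluded by the 13-hydroxy-16-ene unit (acid-induced Wagner–Meerwein shift, electrophilic oxidants), by the 3-hydroxy lactone (retro-aldol epimerisation in base) and by the 2β-hydroxyl (translactonisation in base), so the C7 ester must fall without hydrolysis. The feature that opens the key step is that C19 is a carboxyl carbon bonded only to O10 and C4, and that C4 is α to the oxygenated C3. With C3 as a ketone and C1=C2 in place, C4 is the only enolisable carbon of ring A, and C4–C19 becomes the bond between that enolate and a carbonate held on O10, 1,3-diaxial to it.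

## Retrosynthesis

**37 ⇐ 36 ⇐ 35 ⇐ 33 (O–C2 and H–C3).** The diol is taken back through the protected diol 36 and the ketol 35 to the 1-en-3-one 33. Dihydroxylation of a 2-ene would make the same diol in one step but would also oxidise C16=C17. From 33, conjugate hydride addition gives the only possible enolate (C2=C3), which is oxygenated on the open β face; a bulky hydride then sets the axial 3β-alcohol. A silyl ether on O13 and a 2-(trimethylsilyl)ethyl ester on C7 let one fluoride treatment finish the synthesis without base or acid.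

**33 ⇐ 31 (C4–C19, key step).** Cutting C4–C19 removes the lactone ring and the quaternary C4 together and leaves the 10α-(4-nitrophenyl carbonate) 31 of a ring A enone. The neighbouring cuts are weaker. Cutting C19–O10 needs an intermolecular, face-selective quaternisation of C4 and a cation or alkene at C10. Cutting C3–C4 needs the lactone before ring A exists. In the chosen cut the new carbon is carried by O10 and can reach only the α face of C4. The forward reaction must enolise only at C4, acylate on carbon, and expel a leaving group that cannot reopen the product.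

**31 ⇐ 28 ⇐ 27 ⇐ 26 (O10–C19, C1=C2).** The carbonate comes from the tertiary alcohol 28 and 4-nitrophenyl chloroformate 29. The hydroxy enone 28 comes from the allylic diol 27 by oxidation, and ring A of 27 is cut at C1=C2 (ring-closing metathesis) to the diene diol 26. This cut is preferred to any closure of ring B onto ring A because the metathesis bond is remote from C5 and C10, so a trans junction set beforehand on the cyclopentane is simply carried over.

**26 ⇐ 25 ⇐ 20 + 22 (C10–C1, C3–C2, C5–C4).** Both vinyl groups of 26 come from one reagent acting on the keto aldehyde 25. The addition to the C10 ketone sets O10 α because the nucleophile enters from the convex β face, anti to the C5 side chain and to ring C. The C5–C4 bond is cut as a Michael addition of the C5 enolate of the ring B ketone 20 to (E)-1-nitropropene 22 (from 1-nitropropan-2-ol 21). The nitro group is a latent C3 aldehyde, and a nitroalkene is preferred to a secondary α-halo carbonyl electrophile, which alkylates ketone enolates poorly.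

**20 ⇐ 19 ⇐ 18 ⇐ 17 ⇐ 16 ⇐ 13 + 14 (C9–C10, C5–C6).** Ring B is cut at C9–C10 as a 5-exo acyl radical closure of selenoester 18 onto the C9=C11 alkene. It delivers the ketone needed next and should add to C9 on the face away from the C15–C16 bridge, which is the cis B/C junction with 9β-H. C5–C6 is cut as the alkylation of the ester enolate of 13 with allyl bromoacetate 14 (to 16, then acid 17). C6 is left to equilibration (19 to 20).

**13 ⇐ 12 ⇐ 11 (C13–C16).** Ring D, the bridgehead carbinol and the exocyclic methylene are cut together at C13–C16: an alkenylchromium made from the 2-bromoallyl group of 11 adds to the C13 ketone (12, then silyl ether 13). Closing ring D before ring B means the bicycle later steers C9.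

**11 ⇐ 10 ⇐ 8 ⇐ 6 ⇐ 4 ⇐ 1 + 2 (C8–C15, C6 insertion).** The β,γ-unsaturated ketone 11 is the hydrolysed Birch product 10. Its CH2CO2R arm comes by Arndt–Eistert homologation (diazoketone 8) of acid 6, and the quaternary C8 comes from the Birch reductive alkylation of 3-methoxybenzoic acid 1 with 2,3-dibromopropene 2. The racemic acid 4 is resolved to 6 at this point, where C8 is the only stereocentre.

## Roads not taken

**Alternative 1:** cut C8–C9 and C11–C12 and form rings B and C by an intramolecular Diels–Alder reaction. The acyclic malonate A1 (C9=C11 vinyl ketone tethered to a C12=C13–C14=C8 silyloxydiene) would give the cis-hydrindanone silyl enol ether A2 with the propargyl group on C8.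
- Merits: two rings, the quaternary C8 and the cis B/C junction from an acyclic precursor in one step, with the C13 oxygen and the ring D handle in place. In steps to the B/C bicycle this is shorter than the chosen ring C, ring D, ring B order.
- Weak points: the diene terminus C8 is fully substituted, so the cycloaddition is slow while the vinyl ketone polymerises. A1 has no stereocentre, so the absolute configuration rests on a chiral catalyst acting on a hindered cycloaddition. The gem-diester at C6 must later lose one ester with control of C6.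
- Comparison: a catalytic asymmetric version would waste no material, whereas the chosen route gives up half in a resolution. Against that, the chosen route fixes C8 before any ring is closed and every later ring closure is steered by it. A2 also leaves the trans A/B junction, O10 and the C4 lactone untouched.

**Alternative 2:** cut C13–C16 by a ketyl–alkyne closure. SmI2 would reduce the C13 ketone of the cis-hydrindane A3 (propargyl on C8, C10 ketal, C6 ester) and the ketyl would add to C16 to give the B/C/D carbinol A4.
- Merits: ring D, the tertiary alcohol and the methylene in one step. This reaction type is more firmly precedented for such bridged carbinols than the organochromium closure used in step 6.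
- Weak points: A3 must first be made with three stereocentres and a protected C10. SmI2 must spare the ester, and the step says nothing about ring A or the lactone.
- Comparison: the chosen route makes the same bond earlier, on a monocyclic ketone, and keeps the ketyl–alkyne closure as its fallback. What it sets against the better precedent is the order of events: with ring D closed first, the bicycle controls C9 in the ring B closure.

**Alternative 3:** cut C2–C3 by a pinacol coupling. SmI2 would couple the C2 and C3 aldehydes of the lactone dialdehyde A5 to close ring A as the cis-diol A6, the methyl ester 13-methoxymethyl ether of 37.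
- Merits: ring A and both carbinol centres in the last C–C bond formation, with no later change of oxidation state. At the end of the synthesis this is shorter than the three steps from 33 to 36.
- Weak points: A5 needs the lactone and the quaternary C4 built without ring A, so nothing fixes which face of C4 takes the methyl and which the formyl group. The C3 aldehyde is a neopentyl formyl group on a lactone α-carbon and is prone to deformylation. The coupling should give a cis-diol, but whether 2β,3β or 2α,3α is not secured by the structure.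
- Comparison: the chosen plan is longer at the end, but it sets C4 by delivery from O10 and sets C2 and C3 on a rigid lactone-bridged ring.

Key step: step 19

Assumption: which enantiomer of 1-phenylethylamine gives the less soluble salt with the (R)-acid cannot be predicted; the one to use in step 2 is assigned by a test crystallisation.

## Route

Step 1
Reactants: 1 3-methoxybenzoic acid; 2 2,3-dibromoprop-1-ene
Product: 4 rac-1-(2-bromoprop-2-en-1-yl)-3-methoxycyclohexa-2,5-diene-1-carboxylic acid, via dilithium dienediolate 3 (not isolated)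
Conditions: Li (3.2 equiv), NH3(l)–THF, −78 °C; then 2, −78 °C; NH4Cl; cold aq. citric acid to pH 4
Reagents that add atoms: none
Why: Birch reduction of the benzoic acid gives the 1,4-dihydro dianion with the methoxy group left on an sp2 carbon, and Birch reductive alkylation at the carboxyl-bearing carbon by the allylic bromide should set the quaternary C8 (racemic) while sparing the vinylic bromide.

Step 2
Reactants: 4 rac-1-(2-bromoprop-2-en-1-yl)-3-methoxycyclohexa-2,5-diene-1-carboxylic acid
Product: 6 (R)-1-(2-bromoprop-2-en-1-yl)-3-methoxycyclohexa-2,5-diene-1-carboxylic acid, via 1-phenylethylammonium salt 5 (not isolated)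
Conditions: 1-phenylethylamine (0.55 equiv, whichever enantiomer gives the less soluble salt with the (R)-acid), EtOAc–i-PrOH, recrystallisation; salt partitioned between Et2O and cold aq. citric acid
Reagents that add atoms: none
Why: Classical resolution through diastereomeric ammonium carboxylates; C8 is the only stereocentre here and every later centre is relayed from it.

Step 3
Reactants: 6 (R)-1-(2-bromoprop-2-en-1-yl)-3-methoxycyclohexa-2,5-diene-1-carboxylic acid
Product: 8 1-[(R)-1-(2-bromoprop-2-en-1-yl)-3-methoxycyclohexa-2,5-dien-1-yl]-2-diazoethan-1-one, via acid chloride 7 (not isolated)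
Conditions: 1-chloro-N,N,2-trimethylprop-1-en-1-amine, CH2Cl2, 0 °C; then CH2N2 (3 equiv), Et2O, 0 °C
Reagents that add atoms: diazomethane, C=[N+]=[N-]
Why: First stage of an Arndt–Eistert homologation; the chloroenamine makes the acid chloride without free HCl so the enol ether survives, and excess diazomethane is acylated and scavenges HCl.

Step 4
Reactants: 8 1-[(R)-1-(2-bromoprop-2-en-1-yl)-3-methoxycyclohexa-2,5-dien-1-yl]-2-diazoethan-1-one
Product: 10 2-(trimethylsilyl)ethyl 2-[(S)-1-(2-bromoprop-2-en-1-yl)-3-methoxycyclohexa-2,5-dien-1-yl]acetate, via ketene 9 (not isolated)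
Conditions: PhCO2Ag (0.1 equiv), Et3N, Me3SiCH2CH2OH (5 equiv), THF, rt, dark
Reagents that add atoms: 2-(trimethylsilyl)ethanol, OCC[Si](C)(C)C
Why: Wolff rearrangement: the quaternary carbon migrates with retention to give ketene 9, which the alcohol traps; the new CH2 is C6, the old carboxyl carbon becomes C7, and the descriptor changes to S only through the priority change.

Step 5
Reactants: 10 2-(trimethylsilyl)ethyl 2-[(S)-1-(2-bromoprop-2-en-1-yl)-3-methoxycyclohexa-2,5-dien-1-yl]acetate
Product: 11 2-(trimethylsilyl)ethyl 2-[(R)-1-(2-bromoprop-2-en-1-yl)-5-oxocyclohex-2-en-1-yl]acetate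
Conditions: (CO2H)2·2H2O, THF–H2O, rt
Reagents that add atoms: water, O
Why: Mild acid hydrolysis of a Birch enol ether should free the C13 ketone as the β,γ-unsaturated isomer, keeping the C9=C11 alkene needed for ring B out of conjugation.

Step 6
Reactants: 11 2-(trimethylsilyl)ethyl 2-[(R)-1-(2-bromoprop-2-en-1-yl)-5-oxocyclohex-2-en-1-yl]acetate
Product: 12 2-(trimethylsilyl)ethyl 2-[(1R,5S)-5-hydroxy-6-methylidenebicyclo[3.2.1]oct-2-en-1-yl]acetate
Conditions: CrCl2 (5 equiv), NiCl2 (2 mol%), DMF, rt; aq. NH4Cl
Reagents that add atoms: none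
Why: Intramolecular Nozaki–Hiyama–Kishi reaction: nickel-catalysed formation of the alkenylchromium at C16 and 1,2-addition to the C13 ketone (only the five-membered closure is possible) should close ring D with the 13-hydroxyl and the C16 methylene; the C13 configuration is fixed by the bridge to C8.

Step 7
Reactants: 12 2-(trimethylsilyl)ethyl 2-[(1R,5S)-5-hydroxy-6-methylidenebicyclo[3.2.1]oct-2-en-1-yl]acetate
Product: 13 2-(trimethylsilyl)ethyl 2-[(1R,5S)-5-(tert-butyldimethylsilyloxy)-6-methylidenebicyclo[3.2.1]oct-2-en-1-yl]acetate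
Conditions: t-BuMe2SiOSO2CF3, 2,6-lutidine, CH2Cl2, 0 °C
Reagents that add atoms: tert-butyldimethylsilyl trifluoromethanesulfonate, CC(C)(C)[Si](C)(C)OS(=O)(=O)C(F)(F)F
Why: Silylation of the exposed bridgehead tertiary alcohol with a silyl triflate; the bridgehead position cannot ionise, so the allylic carbinol should survive.

Step 8
Reactants: 13 2-(trimethylsilyl)ethyl 2-[(1R,5S)-5-(tert-butyldimethylsilyloxy)-6-methylidenebicyclo[3.2.1]oct-2-en-1-yl]acetate; 14 prop-2-en-1-yl bromoacetate
Product: 16 4-(prop-2-en-1-yl) 1-[2-(trimethylsilyl)ethyl] 2-[5-(tert-butyldimethylsilyloxy)-6-methylidenebicyclo[3.2.1]oct-2-en-1-yl]butanedioate (bicycle as in 13; C6 epimers), via lithium ester enolate 15 (not isolated)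
Conditions: LiN(i-Pr)2, THF, −78 °C; 14, DMPU, −78 to −40 °C
Reagents that add atoms: none
Why: Ester enolate alkylation by the reactive α-bromo ester (SN2) forms C5–C6; C6 is not expected to be controlled here and is corrected in step 12.

Step 9
Reactants: 16 4-(prop-2-en-1-yl) 1-[2-(trimethylsilyl)ethyl] butanedioate of step 8 (C6 epimers)
Product: 17 4-oxo-4-[2-(trimethylsilyl)ethoxy]-3-[5-(tert-butyldimethylsilyloxy)-6-methylidenebicyclo[3.2.1]oct-2-en-1-yl]butanoic acid (C6 epimers)
Conditions: Pd(PPh3)4 (5 mol%), morpholine, THF, rt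
Reagents that add atoms: none
Why: Tsuji–Trost deallylation: zerovalent palladium ionises only the allyl ester and morpholine takes the allyl group, freeing the C10 acid beside the silylethyl ester.

Step 10
Reactants: 17 half acid of step 9 (C6 epimers)
Product: 18 Se-phenyl selenoester of 17 (C6 epimers)
Conditions: N-(phenylselanyl)phthalimide, n-Bu3P, CH2Cl2, 0 °C to rt
Reagents that add atoms: N-(phenylselanyl)phthalimide, O=C1N([Se]c2ccccc2)C(=O)c2ccccc12
Why: Phosphine-mediated redox condensation of a carboxylic acid with the selenylimide gives the selenoester, the standard acyl radical precursor.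

Step 11
Reactants: 18 Se-phenyl selenoester (C6 epimers)
Product: 19 ring B/C/D keto ester as C6 epimers (C10 ketone; 9β-H; 6-CO2CH2CH2SiMe3; 13-OSiMe2t-Bu; 16-methylene)
Conditions: n-Bu3SnH (1.3 equiv), AIBN (0.2 equiv), PhH (0.02 M), 80 °C
Reagents that add atoms: none
Why: Acyl radical cyclisation: the tin radical abstracts PhSe, the C10 acyl radical closes 5-exo-trig onto C9 and the C11 radical takes hydrogen from the stannane. The tether on the bridgehead C8 lies near the alkene plane, and the face of C9 under the C15–C16 bridge is shielded, so addition on the side of the one-carbon C14 bridge should give 9β-H, that is ring B cis-fused to the six-membered ring C.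

Step 12
Reactants: 19 ring B/C/D keto ester (C6 epimers)
Product: 20 6β ring B/C/D keto ester (C10 ketone; 9β-H; 6β-CO2CH2CH2SiMe3; 13-OSiMe2t-Bu; 16-methylene)
Conditions: KOt-Bu (0.2 equiv), t-BuOH–THF, 0 °C to rt; AcOH
Reagents that add atoms: none
Why: Base-mediated epimerisation through the ester enolate; the 6β ester lies on the convex face of the cis-fused B/C bicycle, away from C11 and C12 of ring C, and is expected to be favoured, while C9 next to the ketone should stay in the cis-fused form.

Step 13
Reactants: 21 1-nitropropan-2-ol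
Product: 22 (E)-1-nitroprop-1-ene
Conditions: MeSO2Cl, Et3N (2.2 equiv), CH2Cl2, 0 °C
Reagents that add atoms: none
Why: Mesylation and E1cB elimination of a β-nitro alcohol is the standard route to the (E)-nitroalkene.

Step 14
Reactants: 20 6β ring B/C/D keto ester; 22 (E)-1-nitroprop-1-ene
Product: 25 5α-(1-oxopropan-2-yl) keto aldehyde (C10 ketone; C3 aldehyde; 5β-H; 6β-ester; C4 epimers), via lithium C5 enolate 23 (not isolated), via lithium nitronate 24 (not isolated)
Conditions: LiN(i-Pr)2, THF, −78 °C; 22, −78 °C; then poured into aq. TiCl3–NH4OAc (pH 5–6), THF, 0 °C to rt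
Reagents that add atoms: water, O
Why: The kinetic enolate forms at the less hindered C5 methylene and adds to the nitroalkene (Michael addition) anti to the vicinal 6β ester, placing the side chain α; trivalent titanium then reduces the nitronate to the imine, which hydrolyses to the C3 aldehyde (Nef reaction). C4 is not controlled and is erased in step 19.

Step 15
Reactants: 25 keto aldehyde (C4 epimers)
Product: 26 diene diol: 10α-hydroxy-10β-vinyl; C3 vinyl carbinol (C3 and C4 epimers)
Conditions: CH2=CHMgBr (6 equiv), CeCl3 (6 equiv), THF, −78 to −20 °C; aq. NH4Cl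
Reagents that add atoms: vinylmagnesium bromide, C=C[Mg]Br
Why: Organocerium 1,2-additions (from the Grignard reagent) should reach the aldehyde and the hindered, enolisable ketone without touching the neopentyl ester; C10 is attacked from the convex β face, anti to the C5 side chain and ring C, so the hydroxyl ends α.

Step 16
Reactants: 26 diene diol (C3 and C4 epimers)
Product: 27 ring A allylic diol: 1-ene; 3-OH; 10α-OH; trans A/B (C3 and C4 epimers)
Conditions: second-generation Grubbs catalyst (5 mol%), CH2Cl2 (5 mM), 40 °C
Reagents that add atoms: none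
Why: Ring-closing metathesis of the two monosubstituted vinyl groups forms C1=C2 and ring A; the trans junction is already set at C5 and C10, and the 1,1-disubstituted C16 methylene reacts far more slowly.

Step 17
Reactants: 27 ring A allylic diol (C3 and C4 epimers)
Product: 28 10α-hydroxy-1-en-3-one (C4 epimers)
Conditions: MnO2 (activated), CH2Cl2, rt
Reagents that add atoms: none
Why: Selective oxidation of the secondary allylic alcohol; the tertiary C10 hydroxyl cannot be oxidised.

Step 18
Reactants: 28 10α-hydroxy-1-en-3-one (C4 epimers); 29 4-nitrophenyl chloroformate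
Product: 31 10α-O-(4-nitrophenoxycarbonyl)-1-en-3-one (C4 epimers), via lithium alkoxide 30 (not isolated)
Conditions: LiN(SiMe3)2 (1.0 equiv), THF, −78 °C; 29, −78 to −40 °C; pH 7 buffer
Reagents that add atoms: none
Why: O–H deprotonation is faster than C–H deprotonation and the lithium alkoxide is favoured over the lithium enolate; acylation of the alkoxide by the chloroformate at low temperature gives the mixed carbonate of the hindered tertiary alcohol.

Step 19
Reactants: 31 10α-O-(4-nitrophenoxycarbonyl)-1-en-3-one (C4 epimers)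
Product: 33 1,2-didehydro-3-oxo 19,10-lactone (4β-methyl; 13-OSiMe2t-Bu; 7-silylethyl ester), via lithium C4 enolate 32 (not isolated)
Conditions: LiN(SiMe3)2 (1.15 equiv), THF (0.01 M), −78 to 0 °C; aq. NH4Cl
Reagents that add atoms: none
Why: The base removes H4, the only acidic C–H next to the ketone (C2 is vinylic, C10 has no hydrogen), to give the cross-conjugated enolate 32, whose C4 attacks the carbonyl of the carbonate on the axial 10α oxygen; the tetrahedral intermediate expels 4-nitrophenoxide. The closest known reaction type is the intramolecular Claisen (Dieckmann-type) C-acylation of a ketone enolate by a mixed carbonate, a carbonate-to-carbon acyl transfer. The γ-lactone ring (C4, C5, C10, O, C19) closes in the 5-exo-trig mode, with the enolate double bond outside the new ring. The new quaternary C4 is controlled by C10: the tether reaches only the α face, so C19 ends α and the methyl β whichever C4 epimer of 31 is used. C-acylation is secured over O-acylation because the O-acyl product would need a bridgehead enol double bond that the bicycle cannot hold. Ketone enolisation is secured over ester enolisation by acidity and by the hindrance at C6, and high dilution favours the intramolecular path. 4-Nitrophenoxide is too weak a nucleophile to reopen the non-enolisable keto lactone, so the transfer should be irreversible.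

Step 20
Reactants: 33 1,2-didehydro-3-oxo 19,10-lactone
Product: 35 2β-hydroxy-3-oxo 19,10-lactone, via potassium C2 enolate 34 (not isolated)
Conditions: KBH(s-Bu)3 (1.1 equiv), THF, −78 °C; then 2-(phenylsulfonyl)-3-phenyloxaziridine, −78 °C; AcOH
Reagents that add atoms: 2-(phenylsulfonyl)-3-phenyloxaziridine, O=S(=O)(N1OC1c1ccccc1)c1ccccc1
Why: Conjugate reduction by the bulky borohydride (the carbonyl is shielded by the quaternary C4, the β carbon is unsubstituted) gives the only possible enolate, C2=C3; oxygen transfer from the N-sulfonyloxaziridine comes from the β face, since the α face of C2 lies under the lactone bridge, which sets 2β-OH.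

Step 21
Reactants: 35 2β-hydroxy-3-oxo 19,10-lactone
Product: 36 2β,3β-dihydroxy 19,10-lactone (13-OSiMe2t-Bu; 7-silylethyl ester)
Conditions: KBH(s-Bu)3 (2.5 equiv), THF, −78 °C; aq. NH4Cl
Reagents that add atoms: none
Why: The bulky hydride should add along the equatorial trajectory, as is usual for this reagent with 2-substituted cyclohexanones, giving the axial 3β-alcohol cis to the equatorial 2β-hydroxyl; low temperature and a neutral quench avoid retro-aldol cleavage at C3–C4.

Step 22
Reactants: 36 2β,3β-dihydroxy 19,10-lactone (13-OSiMe2t-Bu; 7-silylethyl ester)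
Product: 37 target gibberellin: (2β,3β)-2,3,13-trihydroxy-20-norgibberell-16-ene-7,19-dioic acid 19,10-lactone
Conditions: (Me2N)3S+ Me3SiF2− (excess), DMF, 0 °C to rt; aq. NaH2PO4
Reagents that add atoms: none
Why: Fluoride cleaves the tertiary silyl ether and fragments the 2-silylethyl ester (carboxylate, ethene, Me3SiF) under nearly neutral conditions, which avoids base-induced retro-aldol or translactonisation and acid-induced rearrangement of the 13-hydroxy-16-ene unit.

## Compound list

1 | 3-methoxybenzoic acid | COc1cccc(c1)C(=O)O | starting material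
2 | 2,3-dibromoprop-1-ene | C=C(Br)CBr | starting material
3 | dilithium (3-methoxycyclohexa-2,5-dien-1-ylidene)methanediolate | [Li+].[Li+].COC1=CC(=C([O-])[O-])C=CC1 | intermediate
4 | rac-1-(2-bromoprop-2-en-1-yl)-3-methoxycyclohexa-2,5-diene-1-carboxylic acid | C=C(Br)CC1(C(=O)O)C=C(OC)CC=C1 | intermediate
5 | 1-phenylethylammonium (R)-1-(2-bromoprop-2-en-1-yl)-3-methoxycyclohexa-2,5-diene-1-carboxylate (the structures of this salt and of F4 do not show the hand of the amine) | C=C(Br)C[C@]1(C(=O)[O-])C=C(OC)CC=C1.CC([NH3+])c1ccccc1 | intermediate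
6 | (R)-1-(2-bromoprop-2-en-1-yl)-3-methoxycyclohexa-2,5-diene-1-carboxylic acid | C=C(Br)C[C@]1(C(=O)O)C=C(OC)CC=C1 | intermediate
7 | (R)-1-(2-bromoprop-2-en-1-yl)-3-methoxycyclohexa-2,5-diene-1-carbonyl chloride | C=C(Br)C[C@]1(C(Cl)=O)C=C(OC)CC=C1 | intermediate
8 | 1-[(R)-1-(2-bromoprop-2-en-1-yl)-3-methoxycyclohexa-2,5-dien-1-yl]-2-diazoethan-1-one | C=C(Br)C[C@]1(C(=O)C=[N+]=[N-])C=C(OC)CC=C1 | intermediate
9 | 2-[(R)-1-(2-bromoprop-2-en-1-yl)-3-methoxycyclohexa-2,5-dien-1-yl]ethen-1-one (ketene) | C=C(Br)C[C@]1(C=C=O)C=C(OC)CC=C1 | intermediate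
10 | 2-(trimethylsilyl)ethyl 2-[(S)-1-(2-bromoprop-2-en-1-yl)-3-methoxycyclohexa-2,5-dien-1-yl]acetate | C=C(Br)C[C@]1(CC(=O)OCC[Si](C)(C)C)C=C(OC)CC=C1 | intermediate
11 | 2-(trimethylsilyl)ethyl 2-[(R)-1-(2-bromoprop-2-en-1-yl)-5-oxocyclohex-2-en-1-yl]acetate | C=C(Br)C[C@]1(CC(=O)OCC[Si](C)(C)C)CC(=O)CC=C1 | intermediate
12 | 2-(trimethylsilyl)ethyl 2-[(1R,5S)-5-hydroxy-6-methylidenebicyclo[3.2.1]oct-2-en-1-yl]acetate | C=C1C[C@]2(CC(=O)OCC[Si](C)(C)C)C[C@@]1(O)CC=C2 | intermediate
13 | 2-(trimethylsilyl)ethyl 2-[(1R,5S)-5-(tert-butyldimethylsilyloxy)-6-methylidenebicyclo[3.2.1]oct-2-en-1-yl]acetate | C=C1C[C@]2(CC(=O)OCC[Si](C)(C)C)C[C@@]1(O[Si](C)(C)C(C)(C)C)CC=C2 | intermediate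
14 | prop-2-en-1-yl bromoacetate | C=CCOC(=O)CBr | starting material
15 | lithium ester enolate of 13 | [Li+].C=C1C[C@]2(C=C([O-])OCC[Si](C)(C)C)C[C@@]1(O[Si](C)(C)C(C)(C)C)CC=C2 | intermediate
16 | 4-(prop-2-en-1-yl) 1-[2-(trimethylsilyl)ethyl] 2-[5-(tert-butyldimethylsilyloxy)-6-methylidenebicyclo[3.2.1]oct-2-en-1-yl]butanedioate; bicycle as in 13, C6 epimers (C6 undefined) | C=C1C[C@]2(C(CC(=O)OCC=C)C(=O)OCC[Si](C)(C)C)C[C@@]1(O[Si](C)(C)C(C)(C)C)CC=C2 | intermediate
17 | 4-oxo-4-[2-(trimethylsilyl)ethoxy]-3-[5-(tert-butyldimethylsilyloxy)-6-methylidenebicyclo[3.2.1]oct-2-en-1-yl]butanoic acid; C6 epimers | C=C1C[C@]2(C(CC(=O)O)C(=O)OCC[Si](C)(C)C)C[C@@]1(O[Si](C)(C)C(C)(C)C)CC=C2 | intermediate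
18 | Se-phenyl selenoester of 17; C6 epimers | C=C1C[C@]2(C(CC(=O)[Se]c3ccccc3)C(=O)OCC[Si](C)(C)C)C[C@@]1(O[Si](C)(C)C(C)(C)C)CC=C2 | intermediate
19 | ring B/C/D keto ester: cyclopentanone (C10=O) cis-fused at C8–C9 to the bicyclo[3.2.1]octane, 9β-H, 13-OSiMe2t-Bu, 16-methylene, 6-CO2CH2CH2SiMe3; C6 epimers | C=C1C[C@]23C[C@@]1(O[Si](C)(C)C(C)(C)C)CC[C@H]2C(=O)CC3C(=O)OCC[Si](C)(C)C | intermediate
20 | 6β epimer of 19 (6β-ester, 6α-H, 9β-H) | C=C1C[C@]23C[C@@]1(O[Si](C)(C)C(C)(C)C)CC[C@H]2C(=O)C[C@@H]3C(=O)OCC[Si](C)(C)C | intermediate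
21 | 1-nitropropan-2-ol | CC(O)C[N+](=O)[O-] | starting material
22 | (E)-1-nitroprop-1-ene | C/C=C/[N+](=O)[O-] | intermediate
23 | lithium C5–C10 enolate of 20 | [Li+].C=C1C[C@]23C[C@@]1(O[Si](C)(C)C(C)(C)C)CC[C@H]2C([O-])=C[C@@H]3C(=O)OCC[Si](C)(C)C | intermediate
24 | lithium nitronate of the Michael adduct (5α side chain, 5β-H; C4 undefined) | [Li+].C=C1C[C@]23C[C@@]1(O[Si](C)(C)C(C)(C)C)CC[C@H]2C(=O)[C@@H](C(C)C=[N+]([O-])[O-])[C@@H]3C(=O)OCC[Si](C)(C)C | intermediate
25 | keto aldehyde: 20 carrying a 5α-(1-oxopropan-2-yl) group (C4 methyl, C3 aldehyde), 5β-H; C4 epimers | C=C1C[C@]23C[C@@]1(O[Si](C)(C)C(C)(C)C)CC[C@H]2C(=O)[C@@H](C(C)C=O)[C@@H]3C(=O)OCC[Si](C)(C)C | intermediate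
26 | diene diol: 10α-hydroxy-10β-vinyl, 5α-(3-hydroxypent-4-en-2-yl); C3 and C4 epimers | C=C1C[C@]23C[C@@]1(O[Si](C)(C)C(C)(C)C)CC[C@H]2[C@](O)(C=C)[C@@H](C(C)C(O)C=C)[C@@H]3C(=O)OCC[Si](C)(C)C | intermediate
27 | ring A allylic diol: 1-ene, 3-hydroxy, 10α-hydroxy, trans A/B (5β-H), 4-methyl; C3 and C4 epimers | C=C1C[C@]23C[C@@]1(O[Si](C)(C)C(C)(C)C)CC[C@H]2[C@]2(O)C=CC(O)C(C)[C@H]2[C@@H]3C(=O)OCC[Si](C)(C)C | intermediate
28 | 10α-hydroxy-1-en-3-one; C4 epimers | C=C1C[C@]23C[C@@]1(O[Si](C)(C)C(C)(C)C)CC[C@H]2[C@]2(O)C=CC(=O)C(C)[C@H]2[C@@H]3C(=O)OCC[Si](C)(C)C | intermediate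
29 | 4-nitrophenyl chloroformate | O=C(Cl)Oc1ccc(cc1)[N+](=O)[O-] | starting material
30 | lithium 10α-alkoxide of 28 | [Li+].C=C1C[C@]23C[C@@]1(O[Si](C)(C)C(C)(C)C)CC[C@H]2[C@]2([O-])C=CC(=O)C(C)[C@H]2[C@@H]3C(=O)OCC[Si](C)(C)C | intermediate
31 | 10α-O-(4-nitrophenoxycarbonyl)-1-en-3-one (key-step precursor); C4 epimers | C=C1C[C@]23C[C@@]1(O[Si](C)(C)C(C)(C)C)CC[C@H]2[C@]2(OC(=O)Oc4ccc(cc4)[N+](=O)[O-])C=CC(=O)C(C)[C@H]2[C@@H]3C(=O)OCC[Si](C)(C)C | intermediate
32 | lithium C3–C4 enolate of 31 | [Li+].C=C1C[C@]23C[C@@]1(O[Si](C)(C)C(C)(C)C)CC[C@H]2[C@]2(OC(=O)Oc4ccc(cc4)[N+](=O)[O-])C=CC([O-])=C(C)[C@H]2[C@@H]3C(=O)OCC[Si](C)(C)C | intermediate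
33 | 1,2-didehydro-3-oxo 19,10-lactone: 4β-methyl, 4α-C19, 10α-O, 5β-H, 6β-ester, 9β-H, 13-OSiMe2t-Bu, silylethyl ester (key-step product) | C=C1C[C@]23C[C@@]1(O[Si](C)(C)C(C)(C)C)CC[C@H]2[C@@]12C=CC(=O)[C@@](C)(C(=O)O1)[C@H]2[C@@H]3C(=O)OCC[Si](C)(C)C | intermediate
34 | potassium C2–C3 enolate from conjugate reduction of 33 | [K+].C=C1C[C@]23C[C@@]1(O[Si](C)(C)C(C)(C)C)CC[C@H]2[C@@]12CC=C([O-])[C@@](C)(C(=O)O1)[C@H]2[C@@H]3C(=O)OCC[Si](C)(C)C | intermediate
35 | 2β-hydroxy-3-oxo 19,10-lactone (13-OSiMe2t-Bu, silylethyl ester) | C=C1C[C@]23C[C@@]1(O[Si](C)(C)C(C)(C)C)CC[C@H]2[C@@]12C[C@H](O)C(=O)[C@@](C)(C(=O)O1)[C@H]2[C@@H]3C(=O)OCC[Si](C)(C)C | intermediate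
36 | 2β,3β-dihydroxy 19,10-lactone with 13-OSiMe2t-Bu and 7-[2-(trimethylsilyl)ethyl] ester: the 13-O-tert-butyldimethylsilyl ether 2-(trimethylsilyl)ethyl ester of 37 | C=C1C[C@]23C[C@@]1(O[Si](C)(C)C(C)(C)C)CC[C@H]2[C@@]12C[C@H](O)[C@H](O)[C@@](C)(C(=O)O1)[C@H]2[C@@H]3C(=O)OCC[Si](C)(C)C | intermediate
37 | target gibberellin: (2β,3β)-2,3,13-trihydroxy-20-norgibberell-16-ene-7,19-dioic acid 19,10-lactone (4β-methyl, 5β-H, 6β-CO2H, 9β-H, 10α-O; descriptors as drawn) | C=C1C[C@]23C[C@@]1(O)CC[C@H]2[C@@]12C[C@H](O)[C@H](O)[C@@](C)(C(=O)O1)[C@H]2[C@@H]3C(=O)O | target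

## Step count and least certain steps

Total: 22 steps. Longest linear sequence: 21 steps (steps 1–12 and 14–22); step 13 is a one-step side branch.

**Step 19 (key step).** The enolate may fail to reach the carbonate carbonyl if ring A keeps the C10 oxygen away from the axial position; intermolecular acyl transfer or loss of the carbonate would then take over. The fallback leaves from 28. Formylation of the tertiary hydroxyl (acetic formic anhydride, pyridine) would give the 10-O-formate F1. LiN(SiMe3)2 would then add the C4 enolate to the formyl carbon, an intramolecular Claisen-type formylation that needs no leaving group, to give the 19,10-lactol F2. Oxidation of the lactol (Ag2CO3 on Celite, or Pr4N RuO4 with N-methylmorpholine N-oxide) returns to the route at 33.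

**Step 6.** The alkenylchromium may be protonated before it adds to the hindered ketone, or the β,γ-enone may drift into conjugation. The fallback makes the same bond by a ketyl–alkyne closure and restarts from 1 with 3-bromoprop-1-yne in place of 2. Birch reductive alkylation gives the racemic propargyl acid F3, and resolution through the 1-phenylethylammonium salt F4, using the amine enantiomer that crystallises with the required acid, gives the (R)-acid F5. Homologation through the acid chloride F6, the diazoketone F7 and the ketene F8 gives the silylethyl ester F9, and hydrolysis gives the ynone F10. SmI2 (HMPA, t-BuOH, THF) then reduces the C13 ketone and the ketyl adds to C16, which returns to the route at 12.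

**Step 11.** The cyclised C11 radical is β to the new ketone and may ring-expand before it is reduced; the acyl radical may also be reduced or lose CO before it cyclises, and addition on the face of C9 under the C15–C16 bridge would erode the selectivity at C9. The fallback leaves from 18. Reduction with n-Bu3SnH catalysed by Pd(PPh3)4 at room temperature (no radical initiator) gives the aldehyde F11. SmI2 with HMPA and t-BuOH in THF then forms the C10 ketyl, which closes 5-exo onto C9 without passing through an acyl radical or a β-keto radical, to give the cyclopentanol F12 as a mixture at C10. Oxidation with Dess–Martin periodinane returns at 19.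

**Step 14.** Proton transfer from the nitroalkene or its polymerisation may compete with the Michael addition, the one-pot reduction of the nitronate may stop short of the aldehyde, and facial selectivity at C5 falls if the C6 ester is not cleanly β after step 12. The fallback leaves from 20. Aldol addition of the C5 lithium enolate to acetaldehyde gives the β-hydroxy ketone F13, and mesylation with elimination (MeSO2Cl, Et3N) gives the (E)-ethylidene ketone F14. 2-Lithio-1,3-dithiane in THF–HMPA adds 1,4 to give the dithiane F15 after protonation at C5. Alkylative hydrolysis (MeI, CaCO3, aq. MeCN) returns at 25.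

**Step 20.** 1,2-Reduction may compete with conjugate reduction, the ketol may isomerise in the basic medium, and oxygen transfer to the boron-bound enolate may be slow. The fallback leaves from 33. Conjugate reduction with [(Ph3P)CuH]6 and trapping with Me3SiCl gives the silyl enol ether F16. Rubottom oxidation with 3-chloroperoxybenzoic acid (1.0 equiv, NaHCO3, −20 °C), in which the enol ether is far more nucleophilic than the C16 methylene, gives the 2β-trimethylsilyloxy ketone F17. Citric acid in MeOH returns at 35.

## Further compounds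

F1 | step 19 | 10α-O-formate of 28 (C4 epimers) | C=C1C[C@]23C[C@@]1(O[Si](C)(C)C(C)(C)C)CC[C@H]2[C@]2(OC=O)C=CC(=O)C(C)[C@H]2[C@@H]3C(=O)OCC[Si](C)(C)C
F2 | step 19 | 19,10-lactol of 33 (C19 hemiacetal, epimers at C19) | C=C1C[C@]23C[C@@]1(O[Si](C)(C)C(C)(C)C)CC[C@H]2[C@@]12C=CC(=O)[C@@](C)(C(O)O1)[C@H]2[C@@H]3C(=O)OCC[Si](C)(C)C
F3 | step 6 | rac-3-methoxy-1-(prop-2-yn-1-yl)cyclohexa-2,5-diene-1-carboxylic acid | C#CCC1(C(=O)O)C=C(OC)CC=C1
F4 | step 6 | 1-phenylethylammonium salt of the (R)-propargyl acid | C#CC[C@]1(C(=O)[O-])C=C(OC)CC=C1.CC([NH3+])c1ccccc1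
F5 | step 6 | (R)-3-methoxy-1-(prop-2-yn-1-yl)cyclohexa-2,5-diene-1-carboxylic acid | C#CC[C@]1(C(=O)O)C=C(OC)CC=C1
F6 | step 6 | acid chloride of F5 | C#CC[C@]1(C(Cl)=O)C=C(OC)CC=C1
F7 | step 6 | diazoketone from F6 (propargyl analogue of 8) | C#CC[C@]1(C(=O)C=[N+]=[N-])C=C(OC)CC=C1
F8 | step 6 | ketene from F7 (propargyl analogue of 9) | C#CC[C@]1(C=C=O)C=C(OC)CC=C1
F9 | step 6 | 2-(trimethylsilyl)ethyl ester, propargyl analogue of 10 (same spatial arrangement at C8) | C#CC[C@]1(CC(=O)OCC[Si](C)(C)C)C=C(OC)CC=C1
F10 | step 6 | ynone, propargyl analogue of 11 (same spatial arrangement at C8) | C#CC[C@]1(CC(=O)OCC[Si](C)(C)C)CC(=O)CC=C1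
F11 | step 11 | C10 aldehyde corresponding to 18 (C6 epimers) | C=C1C[C@]2(C(CC=O)C(=O)OCC[Si](C)(C)C)C[C@@]1(O[Si](C)(C)C(C)(C)C)CC=C2
F12 | step 11 | C10 alcohol corresponding to 19 (cyclopentanol; C6 and C10 epimers) | C=C1C[C@]23C[C@@]1(O[Si](C)(C)C(C)(C)C)CC[C@H]2C(O)CC3C(=O)OCC[Si](C)(C)C
F13 | step 14 | aldol adduct of 20 with acetaldehyde at C5 (epimers at C5 and the carbinol) | C=C1C[C@]23C[C@@]1(O[Si](C)(C)C(C)(C)C)CC[C@H]2C(=O)C(C(C)O)[C@@H]3C(=O)OCC[Si](C)(C)C
F14 | step 14 | (E)-5-ethylidene ketone | C=C1C[C@]23C[C@@]1(O[Si](C)(C)C(C)(C)C)CC[C@H]2C(=O)/C(=C/C)[C@@H]3C(=O)OCC[Si](C)(C)C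
F15 | step 14 | 5α-[1-(1,3-dithian-2-yl)ethyl] ketone (C4 epimers) | C=C1C[C@]23C[C@@]1(O[Si](C)(C)C(C)(C)C)CC[C@H]2C(=O)[C@@H](C(C)C4SCCCS4)[C@@H]3C(=O)OCC[Si](C)(C)C
F16 | step 20 | C2–C3 trimethylsilyl enol ether of the 1,2-dihydro derivative of 33 | C=C1C[C@]23C[C@@]1(O[Si](C)(C)C(C)(C)C)CC[C@H]2[C@@]12CC=C(O[Si](C)(C)C)[C@@](C)(C(=O)O1)[C@H]2[C@@H]3C(=O)OCC[Si](C)(C)C
F17 | step 20 | 2β-trimethylsilyloxy-3-oxo lactone (trimethylsilyl ether of 35) | C=C1C[C@]23C[C@@]1(O[Si](C)(C)C(C)(C)C)CC[C@H]2[C@@]12C[C@H](O[Si](C)(C)C)C(=O)[C@@](C)(C(=O)O1)[C@H]2[C@@H]3C(=O)OCC[Si](C)(C)C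
A1 | alternative 1 | dimethyl 2-{6-[(tert-butyldimethylsilyl)oxy]hepta-4,6-dien-1-yn-4-yl}-2-(2-oxobut-3-en-1-yl)propanedioate (acyclic malonate) | C#CCC(=CC(=C)O[Si](C)(C)C(C)(C)C)C(CC(=O)C=C)(C(=O)OC)C(=O)OC
A2 | alternative 1 | cis-hydrindanone silyl enol ether with C8 propargyl group | C#CC[C@]12C=C(O[Si](C)(C)C(C)(C)C)CC[C@H]1C(=O)CC2(C(=O)OC)C(=O)OC
A3 | alternative 2 | cis-hydrindane keto alkyne (C13 ketone, C8 propargyl, C10 dioxolane, C6 methyl ester) | C#CC[C@]12CC(=O)CC[C@H]1C1(OCCO1)C[C@@H]2C(=O)OC
A4 | alternative 2 | tricyclic B/C/D carbinol with exocyclic methylene | C=C1C[C@]23C[C@@]1(O)CC[C@H]2C4(OCCO4)C[C@@H]3C(=O)OC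
A5 | alternative 3 | lactone dialdehyde (C2 and C3 aldehydes, 13-OCH2OCH3, methyl ester) | C=C1C[C@]23C[C@@]1(OCOC)CC[C@H]2[C@@]1(CC=O)OC(=O)[C@](C)(C=O)[C@H]1[C@@H]3C(=O)OC
A6 | alternative 3 | methyl ester 13-methoxymethyl ether of 37 | C=C1C[C@]23C[C@@]1(OCOC)CC[C@H]2[C@@]12C[C@H](O)[C@H](O)[C@@](C)(C(=O)O1)[C@H]2[C@@H]3C(=O)OC
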